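**Plan**
- Retrosynthesis: the C8 acyl group, the C3 aldehyde level and the C14 acetate are adjusted last; the lactone is cut at O1–C6 and C11–C12 (CO2 + C11 alkenylboronate + axial C6 mesylate), ring B at C7–C8 (aldol) and C6–C7 (acyl–allyl), and C5–C10 by an Ireland–Claisen transform.
- Forward: allylic ester 6 → [3,3] shift (C5–C10, quaternary C10, vinyl group) → 2-bromoallyl ketone → aldol closure of ring B → axial C6 alcohol → boronate and mesylate → carboxylative lactonisation → acetate, C3 oxidation, C8 ester.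
- Stereochemistry: C10 and C5 come from the chair Claisen transition state of a chiral boron enolate; C7 and C8 become equatorial in the chair aldol; C6 comes from equatorial hydride delivery (axial 6β-OH) and its inversion in the key step.
- Enabling feature: in the chair of ring B (C5–C10) the C6–O bond is axial and syn to the axial C10–CH2O arm, while the C11 alkenyl carbon on C7 is equatorial and 1,3 to C6. A carboxylate made at C11 therefore sits behind C6 and can close the five-membered ring O1–C12–C11–C7–C6 only with inversion, which gives the trans-fused lactone.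

Key step: step 11

Remark: elemanolide-type numbering is used (ring B = C5–C10; C1/C2 = vinyl on C10; C14 = CH2O on C10; C4/C15/C3 = propenyl unit on C5 with C3 the future aldehyde; C11/C13/C12 = lactone side chain); β is the face of ring B that carries C14; TBS = tert-butyldimethylsilyl, Bpin = pinacolatoboryl.
Remark: the (S,S)-boron controller of step 4 is assumed to be the matched reagent; if the sense of induction proves opposite, its antipode would be used. In step 6 whichever proline enantiomer matches the substrate is taken.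

**Step 1**
Reactants: 1 4-(TBS-oxy)but-2-yn-1-ol
Product: 2 (Z)-4-(TBS-oxy)-3-iodobut-2-en-1-ol
Conditions: NaAlH2(OCH2CH2OCH3)2, THF, 0 °C; then I2, −78 °C → 0 °C
Reagents that add atoms: iodine, II
Why: Alkoxide-directed trans-hydroalumination of the propargylic alcohol places aluminium on C3 and iodinolysis with retention should give the (Z)-iodide, which fixes the geometry of the later trisubstituted alkene (hydroalumination–iodination of propargylic alcohols).

**Step 2**
Reactants: 2 (Z)-4-(TBS-oxy)-3-iodobut-2-en-1-ol; 3 (1,3-dioxolan-2-ylmethyl)zinc bromide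
Product: 4 (E)-3-[(TBS-oxy)methyl]-4-(1,3-dioxolan-2-yl)but-2-en-1-ol (CH2OH cis to the dioxolanylmethyl arm)
Conditions: Pd(PPh3)4 (5 mol%), 3 (2.5 equiv), THF, 50 °C
Reagents that add atoms: none
Why: Negishi coupling of an alkenyl iodide with an alkylzinc halide under zerovalent palladium catalysis should proceed with retention of alkene geometry and tolerate the free hydroxyl when excess zinc reagent is used.

**Step 3**
Reactants: 4 (E)-3-[(TBS-oxy)methyl]-4-(1,3-dioxolan-2-yl)but-2-en-1-ol; 5 3-methylbut-3-enoic acid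
Product: 6 (E)-3-[(TBS-oxy)methyl]-4-(1,3-dioxolan-2-yl)but-2-en-1-yl 3-methylbut-3-enoate
Conditions: PPh3, DIAD, THF, 0 °C → rt
Reagents that add atoms: none
Why: Mitsunobu esterification should join the primary allylic alcohol and the β,γ-unsaturated acid under neutral conditions, which avoids base-induced conjugation of the acid.

**Step 4**
Reactants: 6 (E)-3-[(TBS-oxy)methyl]-4-(1,3-dioxolan-2-yl)but-2-en-1-yl 3-methylbut-3-enoate
Product: 8 (2S,3R)-3-[(TBS-oxy)methyl]-3-(1,3-dioxolan-2-ylmethyl)-2-(prop-1-en-2-yl)pent-4-enoic acid, via boron ketene acetal 7 (not isolated)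
Conditions: (4S,5S)-2-bromo-1,3-bis{[3,5-bis(trifluoromethyl)phenyl]sulfonyl}-4,5-diphenyl-1,3,2-diazaborolidine (1.2 equiv), i-Pr2NEt, CH2Cl2, −78 °C → rt; aqueous work-up
Reagents that add atoms: none
Why: Ireland–Claisen rearrangement of the (Z)-O-boron enolate (isopropenyl cis to O–B) through a chair, with the C9 arm axial (cis to the allylic CH2O) and the isopropenyl group equatorial, should form the C5–C10 bond, the vinyl group and the quaternary C10 in the required relative sense with C5, while the C2-symmetric sulfonamide ligand on boron selects the enolate face and so the absolute configuration (enantioselective boron-mediated ester-enolate Claisen rearrangement).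

**Step 5**
Reactants: 8 (2S,3R)-3-[(TBS-oxy)methyl]-3-(1,3-dioxolan-2-ylmethyl)-2-(prop-1-en-2-yl)pent-4-enoic acid; 9 2,3-dibromoprop-1-ene
Product: 11 (5S,6R)-2-bromo-6-[(TBS-oxy)methyl]-6-(1,3-dioxolan-2-ylmethyl)-5-(prop-1-en-2-yl)octa-1,7-dien-4-one, via acyl imidazolide 10 (not isolated)
Conditions: 1,1′-carbonyldiimidazole, THF, rt; then In powder, 9, THF/H2O, rt
Reagents that add atoms: none
Why: Barbier-type attack of the allylindium reagent from 9 on the acyl imidazolide should stop at the β,γ-unsaturated ketone (C6–C7 bond), the indium reagent being chosen because 2-haloallyl magnesium or zinc reagents collapse to allene, and the neutral medium limits epimerisation at C5 (indium-mediated allylation of acyl imidazoles).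

**Step 6**
Reactants: 11 (5S,6R)-2-bromo-6-[(TBS-oxy)methyl]-6-(1,3-dioxolan-2-ylmethyl)-5-(prop-1-en-2-yl)octa-1,7-dien-4-one
Product: 13 ring B ketol 2-(1-bromoethenyl)-5-[(TBS-oxy)methyl]-5-ethenyl-3-hydroxy-6-(prop-1-en-2-yl)cyclohexan-1-one (C5 isopropenyl β, C7 bromoethenyl β, C8 OH α, C10 CH2OTBS β and vinyl α), via keto aldehyde 12 (not isolated)
Conditions: PPTS, acetone/H2O, 55 °C; then the matched proline enantiomer (30 mol%), DMSO, rt
Reagents that add atoms: water, O
Why: Acetal hydrolysis frees the C8 aldehyde and the proline enamine formed at the less hindered C7 methylene should add in a 6-enolendo aldol through the chair that keeps the C5 isopropenyl group equatorial (C10 CH2OTBS axial), so the new C8 hydroxyl and C7 bromoethenyl group end equatorial and trans, as the ketol (proline-catalysed intramolecular aldol addition).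

**Step 7**
Reactants: 13 ring B ketol
Product: 14 8α-TBS ether of 13
Conditions: TBSOTf, 2,6-lutidine, CH2Cl2, −78 °C
Reagents that add atoms: tert-butyldimethylsilyl triflate, CC(C)(C)[Si](C)(C)OS(=O)(=O)C(F)(F)F
Why: Low-temperature silylation of the secondary hydroxyl with a silyl triflate and a hindered base should protect C8–OH before the β-hydroxy ketone can dehydrate or undergo retro-aldol cleavage.

**Step 8**
Reactants: 14 8α-TBS ether of 13
Product: 15 6β-alcohol (axial OH at C6, cis to the C5 and C7 substituents)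
Conditions: LiBH(s-Bu)3, THF, −78 °C
Reagents that add atoms: none
Why: The bulky hydride should attack the C6 carbonyl along the equatorial (α) trajectory, the axial approach being blocked by the syn-axial C10 CH2OTBS arm, and so deliver the axial 6β-alcohol (trialkylborohydride reduction of a 2,6-disubstituted cyclohexanone).

**Step 9**
Reactants: 15 6β-alcohol
Product: 16 C11 alkenyl-Bpin 6β-alcohol
Conditions: PdCl2(dppf) (5 mol%; dppf = 1,1′-bis(diphenylphosphino)ferrocene), KOAc, 1,4-dioxane, 80 °C
Reagents that add atoms: bis(pinacolato)diboron, CC1(C)OB(OC1(C)C)B1OC(C)(C)C(C)(C)O1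
Why: Miyaura borylation should convert the 1,1-disubstituted alkenyl bromide into the pinacol boronate without touching the silyl ethers, the free hydroxyl or the other alkenes.

**Step 10**
Reactants: 16 C11 alkenyl-Bpin 6β-alcohol
Product: 17 6β-mesylate
Conditions: MsCl, Et3N, CH2Cl2, −20 °C
Reagents that add atoms: methanesulfonyl chloride, CS(=O)(=O)Cl
Why: Sulfonylation through the small sulfene intermediate should reach the hindered axial hydroxyl and install the leaving group with retention at C6.

**Step 11**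
Reactants: 17 6β-mesylate
Product: 19 8α,14-bis(TBS-oxy)-elema-1,4(15),11(13)-trien-12,6α-olide (trans-fused α-methylene-γ-lactone), via potassium carboxylate 18 (not isolated)
Conditions: (IPr)CuCl (5 mol%; IPr = 1,3-bis(2,6-diisopropylphenyl)imidazol-2-ylidene), KOt-Bu (1.05 equiv), THF, rt; then CO2 (1 atm), 65 °C; then DMF, 60 °C
Reagents that add atoms: carbon dioxide, O=C=O
Why: The alkoxide turns the alkenyl-Bpin into its borate, which transmetallates to monovalent copper to give the C11 alkenylcopper; this inserts CO2 (C11–C12 bond) and the potassium carboxylate 18 then displaces the axial C6 mesylate from the rear (O1–C6 bond), so both bonds form in one flask. The closest known reaction types are the copper–carbene-catalysed carboxylation of alkenylboronic esters with CO2 and the invertive lactonisation of carboxylate salts onto secondary sulfonates in dipolar aprotic solvent. The one ring closed is the γ-lactone, by 5-exo-tet attack of carboxylate oxygen on C6. The only stereocentre touched is C6, which the SN2 trajectory inverts from β (axial) to α (equatorial), giving the trans ring fusion; C7 is not touched. The step needs substitution to win over E2 toward H5 or H7 and over attack of base on the mesylate; this is secured by using one equivalent of alkoxide that is bound as borate, by five-membered intramolecular delivery of a weakly basic carboxylate, and by relief of the syn-axial C6–O/C10–CH2O interaction on inversion.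

**Step 12**
Reactants: 19 bis-TBS lactone
Product: 20 8α,14-dihydroxy-elema-1,4(15),11(13)-trien-12,6α-olide
Conditions: HF·pyridine, pyridine/THF, 0 °C → rt
Reagents that add atoms: none
Why: Buffered HF should cleave both silyl ethers without conjugate addition to the α-methylene lactone, which basic fluoride sources could cause.

**Step 13**
Reactants: 20 diol lactone
Product: 21 14-acetoxy-8α-hydroxy-elema-1,4(15),11(13)-trien-12,6α-olide
Conditions: Ac2O (1.1 equiv), 2,4,6-collidine, CH2Cl2, −20 °C
Reagents that add atoms: acetic anhydride, CC(=O)OC(C)=O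
Why: The primary C14 hydroxyl should be acetylated selectively over the more hindered secondary C8 hydroxyl with a limiting amount of anhydride and a weak hindered base.

**Step 14**
Reactants: 21 14-acetate
Product: 23 14-acetoxy-8α-hydroxy-3-oxo-elema-1,4(15),11(13)-trien-12,6α-olide (C5 bears C(=CH2)CHO), via allylic alcohol 22 (not isolated)
Conditions: SeO2 (30 mol%), t-BuOOH, CH2Cl2, rt; then MnO2, CH2Cl2, rt
Reagents that add atoms: selenium dioxide, O=[Se]=O; tert-butyl hydroperoxide, CC(C)(C)OO
Why: The ene/[2,3] sequence of allylic oxidation should act only on the electron-rich isopropenyl group (the vinyl group has no allylic hydrogen, the lactone methylene is electron-poor, H5 is shielded by the quaternary C10) and MnO2 should then oxidise only the primary allylic alcohol, leaving C8–OH.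

**Step 15**
Reactants: 24 2-(hydroxymethyl)prop-2-enoic acid
Product: 26 2-[(TBS-oxy)methyl]prop-2-enoic acid, via silyl ester 25 (not isolated)
Conditions: TBSCl (2.2 equiv), imidazole, DMF, rt; then K2CO3, MeOH/THF/H2O, 0 °C; acidify
Reagents that add atoms: tert-butyl(chloro)dimethylsilane, CC(C)(C)[Si](C)(C)Cl
Why: Bis-silylation followed by selective hydrolysis of the labile silyl ester should give the O-protected acid needed for the C8 ester.

**Step 16**
Reactants: 23 hydroxy enal lactone; 26 2-[(TBS-oxy)methyl]prop-2-enoic acid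
Product: 27 TBS ether of the target (8α-ester)
Conditions: DCC, DMAP (20 mol%), CH2Cl2, 0 °C → rt
Reagents that add atoms: none
Why: Steglich esterification should acylate the remaining secondary C8 hydroxyl with retention and leave the enal, acetate and lactone intact.

**Step 17**
Reactants: 27 TBS ether of the target
Product: 28 target, CNP0185525.1
Conditions: HF·pyridine, THF, 0 °C
Reagents that add atoms: none
Why: Mild acidic fluoride should remove the primary allylic silyl ether without acyl migration or addition to the three Michael acceptors.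

**Compound list**
1 | 4-(TBS-oxy)but-2-yn-1-ol | OCC#CCO[Si](C)(C)C(C)(C)C | starting material
2 | (Z)-4-(TBS-oxy)-3-iodobut-2-en-1-ol | OC/C=C(\I)CO[Si](C)(C)C(C)(C)C | intermediate
3 | (1,3-dioxolan-2-ylmethyl)zinc bromide | Br[Zn]CC1OCCO1 | starting material
4 | (E)-3-[(TBS-oxy)methyl]-4-(1,3-dioxolan-2-yl)but-2-en-1-ol | OC/C=C(\CC1OCCO1)CO[Si](C)(C)C(C)(C)C | intermediate
5 | 3-methylbut-3-enoic acid | C=C(C)CC(=O)O | starting material
6 | (E)-3-[(TBS-oxy)methyl]-4-(1,3-dioxolan-2-yl)but-2-en-1-yl 3-methylbut-3-enoate | C=C(C)CC(=O)OC/C=C(\CC1OCCO1)CO[Si](C)(C)C(C)(C)C | intermediate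
7 | (Z)-O-boron ketene acetal of 6 with the (S,S)-bis(sulfonamido) ligand on boron | C=C(C)/C=C(\OB1N(S(=O)(=O)c2cc(cc(c2)C(F)(F)F)C(F)(F)F)[C@@H](c2ccccc2)[C@H](c2ccccc2)N1S(=O)(=O)c1cc(cc(c1)C(F)(F)F)C(F)(F)F)OC/C=C(\CC1OCCO1)CO[Si](C)(C)C(C)(C)C | intermediate
8 | (2S,3R)-3-[(TBS-oxy)methyl]-3-(1,3-dioxolan-2-ylmethyl)-2-(prop-1-en-2-yl)pent-4-enoic acid | C=C[C@](CO[Si](C)(C)C(C)(C)C)(CC1OCCO1)[C@H](C(C)=C)C(=O)O | intermediate
9 | 2,3-dibromoprop-1-ene | C=C(Br)CBr | starting material
10 | acyl imidazolide of 8 | C=C[C@](CO[Si](C)(C)C(C)(C)C)(CC1OCCO1)[C@H](C(C)=C)C(=O)n1ccnc1 | intermediate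
11 | (5S,6R)-2-bromo-6-[(TBS-oxy)methyl]-6-(1,3-dioxolan-2-ylmethyl)-5-(prop-1-en-2-yl)octa-1,7-dien-4-one | C=C[C@](CO[Si](C)(C)C(C)(C)C)(CC1OCCO1)[C@H](C(C)=C)C(=O)CC(Br)=C | intermediate
12 | keto aldehyde (C8 aldehyde freed from 11) | C=C[C@](CO[Si](C)(C)C(C)(C)C)(CC=O)[C@H](C(C)=C)C(=O)CC(Br)=C | intermediate
13 | ring B ketol (C6 ketone, 8α-OH, 7β-(1-bromoethenyl), 5β-isopropenyl) | C=C[C@]1(CO[Si](C)(C)C(C)(C)C)C[C@H](O)[C@@H](C(Br)=C)C(=O)[C@H]1C(C)=C | intermediate
14 | 8α-TBS ether of 13 | C=C[C@]1(CO[Si](C)(C)C(C)(C)C)C[C@H](O[Si](C)(C)C(C)(C)C)[C@@H](C(Br)=C)C(=O)[C@H]1C(C)=C | intermediate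
15 | 6β-alcohol | C=C[C@]1(CO[Si](C)(C)C(C)(C)C)C[C@H](O[Si](C)(C)C(C)(C)C)[C@@H](C(Br)=C)[C@@H](O)[C@H]1C(C)=C | intermediate
16 | C11 alkenyl-Bpin 6β-alcohol | C=C[C@]1(CO[Si](C)(C)C(C)(C)C)C[C@H](O[Si](C)(C)C(C)(C)C)[C@@H](C(=C)B2OC(C)(C)C(C)(C)O2)[C@@H](O)[C@H]1C(C)=C | intermediate
17 | 6β-mesylate | C=C[C@]1(CO[Si](C)(C)C(C)(C)C)C[C@H](O[Si](C)(C)C(C)(C)C)[C@@H](C(=C)B2OC(C)(C)C(C)(C)O2)[C@@H](OS(C)(=O)=O)[C@H]1C(C)=C | intermediate
18 | potassium C12 carboxylate of the 6β-mesylate | C=C[C@]1(CO[Si](C)(C)C(C)(C)C)C[C@H](O[Si](C)(C)C(C)(C)C)[C@@H](C(=C)C(=O)[O-])[C@@H](OS(C)(=O)=O)[C@H]1C(C)=C.[K+] | intermediate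
19 | 8α,14-bis(TBS-oxy)-elema-1,4(15),11(13)-trien-12,6α-olide | C=C[C@]1(CO[Si](C)(C)C(C)(C)C)C[C@H](O[Si](C)(C)C(C)(C)C)[C@H]2C(=C)C(=O)O[C@@H]2[C@H]1C(C)=C | intermediate
20 | 8α,14-dihydroxy-elema-1,4(15),11(13)-trien-12,6α-olide | C=C[C@]1(CO)C[C@H](O)[C@H]2C(=C)C(=O)O[C@@H]2[C@H]1C(C)=C | intermediate
21 | 14-acetoxy-8α-hydroxy-elema-1,4(15),11(13)-trien-12,6α-olide | C=C[C@]1(COC(C)=O)C[C@H](O)[C@H]2C(=C)C(=O)O[C@@H]2[C@H]1C(C)=C | intermediate
22 | 14-acetoxy-3,8α-dihydroxy-elema-1,4(15),11(13)-trien-12,6α-olide | C=C[C@]1(COC(C)=O)C[C@H](O)[C@H]2C(=C)C(=O)O[C@@H]2[C@H]1C(=C)CO | intermediate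
23 | 14-acetoxy-8α-hydroxy-3-oxo-elema-1,4(15),11(13)-trien-12,6α-olide | C=C[C@]1(COC(C)=O)C[C@H](O)[C@H]2C(=C)C(=O)O[C@@H]2[C@H]1C(=C)C=O | intermediate
24 | 2-(hydroxymethyl)prop-2-enoic acid | C=C(CO)C(=O)O | starting material
25 | TBS 2-[(TBS-oxy)methyl]prop-2-enoate | C=C(CO[Si](C)(C)C(C)(C)C)C(=O)O[Si](C)(C)C(C)(C)C | intermediate
26 | 2-[(TBS-oxy)methyl]prop-2-enoic acid | C=C(CO[Si](C)(C)C(C)(C)C)C(=O)O | intermediate
27 | TBS ether of the target | C=C[C@]1(COC(C)=O)C[C@H](OC(=O)C(=C)CO[Si](C)(C)C(C)(C)C)[C@H]2C(=C)C(=O)O[C@@H]2[C@H]1C(=C)C=O | intermediate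
28 | CNP0185525.1 | C=C[C@]1(COC(C)=O)C[C@H](OC(=O)C(=C)CO)[C@H]2C(=C)C(=O)O[C@@H]2[C@H]1C(=C)C=O | target

**Totals**
Total step count: 17. Longest linear sequence: 16 (steps 1–14, 16, 17).

**Steps most likely to fail**

Step 11 (key step). E2 loss of the axial mesylate toward H5 or H7, or protodeboronation before CO2 capture, may outrun substitution. The lactone would then be closed by acyl–oxygen rather than alkyl–oxygen bond formation. Setting out from alcohol 15, Mitsunobu inversion (4-nitrobenzoic acid, PPh3, DIAD, toluene) would give the 6α-(4-nitrobenzoate) F1, and methanolysis (K2CO3, MeOH) the 6α-alcohol F2. Palladium-catalysed cyclocarbonylation of this 2-bromo homoallylic alcohol (Pd(PPh3)4, CO 1 atm, Et3N, MeCN, 60 °C) would come back to the route at lactone 19.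

Step 6. The enamine aldol may suffer from isomerisation of the β,γ-unsaturated ketone through its dienamine, from dehydration of the ketol, or from poor facial selectivity. Setting out from keto aldehyde 12, deliberate aldol condensation (pyrrolidinium acetate, CH2Cl2) would give the cross-conjugated enone F3. Nucleophilic epoxidation from the α face, anti to the axial CH2OTBS arm (H2O2, NaOH, MeOH, 0 °C), would give the epoxy ketone F4. Reductive cleavage of its Cα–O bond (SmI2, THF/MeOH, −90 °C) would come back to the route at ketol 13.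

Step 4. Enolisation by the bulky boron bromide may be sluggish, the Lewis-acidic boron may attack the acetal, or the facial selectivity may be low. Setting out from ester 6, an achiral Ireland–Claisen rearrangement (LDA, Me3SiCl, THF/DMPU, −78 °C → rt; same enolate geometry and chair) would give the racemic acid F5 of the same relative configuration. Resolution by crystallisation of its 1-phenylethylammonium salt F6 (from the amine enantiomer that delivers 8) and acidification would come back to the route at acid 8.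

**Further compounds**
F1 | step 11 | 6α-(4-nitrobenzoate) of the epimer of 15 | C=C[C@]1(CO[Si](C)(C)C(C)(C)C)C[C@H](O[Si](C)(C)C(C)(C)C)[C@@H](C(Br)=C)[C@H](OC(=O)c2ccc(cc2)[N+](=O)[O-])[C@H]1C(C)=C
F2 | step 11 | 6α-alcohol (C6 epimer of 15) | C=C[C@]1(CO[Si](C)(C)C(C)(C)C)C[C@H](O[Si](C)(C)C(C)(C)C)[C@@H](C(Br)=C)[C@H](O)[C@H]1C(C)=C
F3 | step 6 | 2-(1-bromoethenyl)-5-[(TBS-oxy)methyl]-5-ethenyl-6-(prop-1-en-2-yl)cyclohex-2-en-1-one | C=C[C@]1(CO[Si](C)(C)C(C)(C)C)CC=C(C(Br)=C)C(=O)[C@H]1C(C)=C
F4 | step 6 | 7α,8α-epoxy ketone from F3 | C=C[C@]1(CO[Si](C)(C)C(C)(C)C)C[C@@H]2O[C@]2(C(Br)=C)C(=O)[C@H]1C(C)=C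
F5 | step 4 | racemic acid (8 and its enantiomer) | C=C[C@](CO[Si](C)(C)C(C)(C)C)(CC1OCCO1)[C@H](C(C)=C)C(=O)O.C=C[C@@](CO[Si](C)(C)C(C)(C)C)(CC1OCCO1)[C@@H](C(C)=C)C(=O)O
F6 | step 4 | 1-phenylethylammonium salt of 8 (the structure does not show the hand of the amine) | C=C[C@](CO[Si](C)(C)C(C)(C)C)(CC1OCCO1)[C@H](C(C)=C)C(=O)[O-].CC([NH3+])c1ccccc1
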